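**Retrosynthetic overview**
1. Target 28 is the diosphenol [5+2] adduct of a ring-B-contracted abietane quinone with 4-epi-trans-communic acid 24; the C6 hydroxy-aldehyde is unmasked at the end from a cyclic carbonate (steps 18 and 19).
2. Key disconnection: C2–C3 of ring A (C1–C5, C10). Ring A is an unfunctionalised cyclohexane, trans-fused to cyclopentane ring B at C5/C10 and carrying the C4 gem-dimethyl group. Cutting C2–C3 leaves a vinyl group on C10 and a CH2CO2H arm on C4, held trans on ring B, so a C3 radical made by decarboxylation can only close 6-endo (5-exo would give a trans-bicyclo[3.3.0]octane).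
3. Bicyclo[3.2.1]octane: Lewis-acid [5+2] cycloaddition of 2-methoxyquinone 23 (C8, C9, C11, C12, C13 as the five-carbon unit, C14 as the bridge) with the terminal alkene of 24.
4. C5/C10 vicinal pair: Ireland–Claisen rearrangement of a CBS-derived allylic ester of 3,3-dimethylglutarate. Ring B: Friedel–Crafts acylation. C6/C7: methylenation and dihydroxylation.
5. Ring order: ring C (purchased arene) → ring B (step 9) → the two rings of the bicyclo[3.2.1]octane (step 16; labdane decalin purchased) → ring A (step 17). The carbonate ring of steps 12–18 is temporary.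

Key step: step 17

Assumption: 4-epi-trans-communic acid (24), offered by natural-product suppliers as 4-epicommunic acid, is taken as a purchasable starting material; its stereocentres and its diene are used unchanged.

Numbering and abbreviations: the ring-B-contracted abietane unit keeps abietane numbers (ring A: C1–C5, C10; ring B: C5, C6, C8, C9, C10; ring C: C8, C9, C11–C14; C7 = carbon on C6; C20 = methyl on C10). Labdane carbons are primed. α is the face of H5. SEM = CH2OCH2CH2SiMe3; TMSE = CH2CH2SiMe3; Ar = 3-methoxy-4-(propan-2-yl)-2-(SEM-oxy)phenyl.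

**Route**

Step 1
Reactants: 1 3-isopropylcatechol
Product: 2 2-(propan-2-yl)-6-{[2-(trimethylsilyl)ethoxy]methoxy}phenol
Conditions: NaH (1.0 equiv), THF, 0 °C; SEMCl (1.0 equiv), 0 °C → rt
Reagents that add atoms: 2-(trimethylsilyl)ethoxymethyl chloride (SEMCl), C[Si](C)(C)CCOCCl
Why: Williamson-type O-alkylation of the monosodium catecholate should occur at the more acidic, less hindered oxygen remote from the isopropyl group, leaving the flanked hydroxyl free.

Step 2
Reactants: 2 2-(propan-2-yl)-6-(SEM-oxy)phenol
Product: 3 1-(SEM-oxy)-2-methoxy-3-(propan-2-yl)benzene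
Conditions: MeI, K2CO3, DMF, 50 °C
Reagents that add atoms: iodomethane, CI
Why: Williamson methylation of the remaining hindered phenol differentiates the two oxygens, so that the later C11 phenol can be freed while C12 stays a methyl ether.

Step 3
Reactants: 3 1-(SEM-oxy)-2-methoxy-3-(propan-2-yl)benzene; 4 (E)-4-methoxypent-3-en-2-one
Product: 7 (E)-4-Ar-pent-3-en-2-one, via aryllithium 5 (not isolated), via lithium alkoxide adduct 6 (not isolated)
Conditions: n-BuLi, TMEDA, Et2O, 0 °C; then 4, THF, −78 °C; then 1 M HCl, THF, 0 °C → rt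
Reagents that add atoms: water, O
Why: Directed ortho-metalation at the only hydrogen ortho to the OSEM group, 1,2-addition to the vinylogous ester and acid-induced hydrolysis–dehydration (Stork–Danheiser-type transposition) should give the β-aryl enone as the thermodynamically favoured E isomer.

Step 4
Reactants: 7 (E)-4-Ar-pent-3-en-2-one
Product: 8 (2R,3E)-4-Ar-pent-3-en-2-ol
Conditions: (S)-2-methyl-CBS-oxazaborolidine (10 mol %), BH3·SMe2, THF, −30 °C; then MeOH
Reagents that add atoms: none
Why: Corey–Bakshi–Shibata reduction delivers hydride to the ketone face chosen by the (S)-catalyst (alkenyl as large group, methyl as small group), setting the (R)-carbinol centre that later controls C10 and C5.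

Step 5
Reactants: 9 3,3-dimethylglutaric anhydride; 10 2-(trimethylsilyl)ethanol
Product: 11 3,3-dimethyl-5-oxo-5-[2-(trimethylsilyl)ethoxy]pentanoic acid
Conditions: DMAP (10 mol %), toluene, 80 °C
Reagents that add atoms: none
Why: DMAP-catalysed alcoholysis of the symmetrical cyclic anhydride gives the mono-ester acid without a selectivity issue and without a by-product.

Step 6
Reactants: 8 (2R,3E)-4-Ar-pent-3-en-2-ol; 11 mono-TMSE 3,3-dimethylglutarate
Product: 12 1-[(2R,3E)-4-Ar-pent-3-en-2-yl] 5-[2-(trimethylsilyl)ethyl] 3,3-dimethylpentanedioate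
Conditions: DCC, DMAP (10 mol %), CH2Cl2, 0 °C → rt
Reagents that add atoms: none
Why: Steglich esterification under neutral conditions should acylate the ionisation-prone secondary allylic alcohol without racemisation or allylic transposition.

Step 7
Reactants: 12 allylic diester
Product: 14 (2S,3S,4E)-3-Ar-3-methyl-2-{2-methyl-4-oxo-4-[2-(trimethylsilyl)ethoxy]butan-2-yl}hex-4-enoic acid, via bis(silyl ketene acetal) 13 (not isolated)
Conditions: LiN(iPr)2 (2.5 equiv), Me3SiCl (4 equiv), THF, −78 °C; then 65 °C; 1 M HCl work-up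
Reagents that add atoms: none
Why: Ireland–Claisen rearrangement ([3,3]-sigmatropic) through a chair transition state with the kinetic E(O)-enolate (C5 substituent cis to the allylic oxygen, pseudoaxial), the E-alkene (aryl pseudoequatorial) and the carbinol methyl equatorial should transfer the (R)-carbinol chirality to the quaternary C10 and the adjacent C5 in one step, while the second, non-allylic ketene acetal simply reverts to the TMSE ester on work-up.

Step 8
Reactants: 14 (2S,3S,4E)-hex-4-enoic acid
Product: 15 (2S,3S)-3-Ar-3-methyl-2-{2-methyl-4-oxo-4-[2-(trimethylsilyl)ethoxy]butan-2-yl}pent-4-enoic acid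
Conditions: second-generation Hoveyda–Grubbs catalyst (10 mol %), ethene (5 bar), toluene, 60 °C
Reagents that add atoms: ethene, C=C
Why: Ethenolysis (cross-metathesis with ethene) exchanges the propenyl terminus for CH2, is driven by loss of propene and leaves both stereocentres untouched.

Step 9
Reactants: 15 (2S,3S)-pent-4-enoic acid
Product: 17 2-(trimethylsilyl)ethyl 3-[(1S,2S)-1-ethenyl-6-methoxy-1-methyl-3-oxo-5-(propan-2-yl)-7-(SEM-oxy)-2,3-dihydro-1H-inden-2-yl]-3-methylbutanoate, via mixed trifluoroacetic anhydride 16 (not isolated)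
Conditions: (CF3CO)2O, CH2Cl2, 0 °C
Reagents that add atoms: none
Why: Intramolecular Friedel–Crafts acylation at C8, the only free position ortho to the tether and para to the C12 methoxy group, should close five-membered ring B without touching C5 or C10.

Step 10
Reactants: 17 indanone
Product: 18 methylidene-indane (17 with C6=O replaced by C6=C7H2; C5 and C10 as in 17)
Conditions: Zn, CH2Br2, TiCl4, THF, 0 °C → rt
Reagents that add atoms: dibromomethane, BrCBr
Why: Takai–Lombardo methylenation converts the hindered, enolisable aryl ketone into the exocyclic alkene under non-basic conditions, so the C5 centre next to the carbonyl should not epimerise.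

Step 11
Reactants: 18 methylidene-indane
Product: 19 C6/C7 diol (6α-hydroxy and 6β-hydroxymethyl)
Conditions: OsO4 (2 mol %), NMO (1.05 equiv), acetone/H2O, 0 °C
Reagents that add atoms: 4-methylmorpholine N-oxide, C[N+]1([O-])CCOCC1; water, O
Why: Upjohn dihydroxylation should attack the electron-rich 1,1-disubstituted styrene-type alkene in preference to the neopentylic vinyl group and from the face opposite to the bulky C5 side chain, which sets C6 with the hydroxyl α and the CH2OH (C7) β.

Step 12
Reactants: 19 C6/C7 diol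
Product: 20 C6/C7 cyclic carbonate (spiro-1,3-dioxolan-2-one at C6)
Conditions: 1,1'-carbonyldiimidazole, DMAP (10 mol %), CH2Cl2, rt → 40 °C
Reagents that add atoms: 1,1'-carbonyldiimidazole, O=C(n1ccnc1)n1ccnc1
Why: Carbonylation of the 1,2-diol (acyl-imidazole at the primary hydroxyl, then 5-exo closure on the tertiary one) masks both oxygens as a non-nucleophilic cyclic carbonate that tolerates the later Lewis acid.

Step 13
Reactants: 20 cyclic carbonate
Product: 21 C11 phenol carboxylic acid (SEM and TMSE removed)
Conditions: Bu4NF (4 equiv), THF, 50 °C; cold 0.5 M HCl work-up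
Reagents that add atoms: none
Why: Fluoride-induced β-silyl fragmentation removes the aryl SEM ether and the TMSE ester in one operation and avoids the acid that would ionise the electron-rich tertiary benzylic C6–O bond.

Step 14
Reactants: 21 phenol acid
Product: 22 12-methoxy-11,14-quinone acid
Conditions: K2NO(SO3)2 (2.5 equiv), KH2PO4 buffer, acetone/H2O, 0 °C → rt
Reagents that add atoms: potassium nitrosodisulfonate, [K+].[K+].[O]N(S(=O)(=O)[O-])S(=O)(=O)[O-]
Why: Teuber oxidation of the phenol with a free para position (C14) should give the 2-methoxy-1,4-benzoquinone, the C12 methyl ether excluding ortho-quinone formation.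

Step 15
Reactants: 22 methoxyquinone acid
Product: 23 N-(acyloxy)phthalimide (redox-active ester) of 22
Conditions: N-hydroxyphthalimide, DIC, DMAP (5 mol %), CH2Cl2, 0 °C → rt
Reagents that add atoms: N-hydroxyphthalimide, O=C1c2ccccc2C(=O)N1O
Why: Carbodiimide esterification converts the only carboxylic acid into the redox-active ester before the second acid (that of 24) enters the molecule.

Step 16
Reactants: 23 methoxyquinone redox-active ester; 24 4-epi-trans-communic acid
Product: 25 [5+2] adduct (bicyclo[3.2.1]octenedione diosphenol with C10 vinyl and C4 arm still open)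
Conditions: TiCl4 (2.5 equiv), CH2Cl2, −78 °C; H2O quench at −78 °C
Reagents that add atoms: water, O
Why: In this Lewis-acid-promoted [5+2] cycloaddition of a 2-alkoxy-1,4-benzoquinone with an alkene (Engler type, related to the perezone cycloaddition), tetravalent titanium chelated by O11 and the C12 methoxy group makes C8 electrophilic, the terminal CH2 of the diene should attack it from the α face (opposite to the C5 side chain and C20), and the allyl cation should close on C13 with the labdane substituent endo, which sets C8, C13 and C14′, while hydrolysis of the C12 oxocarbenium ion releases the diosphenol.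

Step 17
Reactants: 25 [5+2] adduct
Product: 26 ring-A-closed carbonate (full carbon skeleton)
Conditions: Ru(bpy)3(PF6)2 (2 mol %), Hantzsch ester (1.5 equiv, added over 6 h), iPr2NEt (3 equiv), CH2Cl2, 0.002 M, blue LEDs, 25 °C
Reagents that add atoms: none
Why: Single-electron reduction of the N-acyloxyphthalimide by the photoreduced ruthenium complex cleaves the N–O bond and expels CO2 to give the primary C3 radical, which adds to the terminal carbon (C2) of the C10 vinyl group, and the resulting secondary C1 radical is quenched by hydrogen-atom transfer from the Hantzsch ester. The closest known reaction type is the reductive decarboxylative radical cyclisation of redox-active esters onto alkenes (photoredox generation of alkyl radicals followed by Giese-type hydroalkylation). Ring A closes in the 6-endo-trig mode because 5-exo attack at C1 would build a trans-fused bicyclo[3.3.0]octane on the trans-disposed C5 and C10 arms and would have to hit the neopentylic internal carbon. No new stereocentre is formed: the trans A/B fusion is read out from the C5/C10 pair fixed in step 7, and the C4 gem-dimethyl group (Thorpe–Ingold effect) holds the radical near the alkene. The step needs chemoselectivity for the vinyl terminus over the enedione carbon C9, over the labdane alkenes and over premature reduction: C9 is fully substituted, shielded by C20 and would give a strained bicyclo[2.2.1] system, the diosphenol is present as its unreactive enolate, the labdane alkenes can only react intermolecularly at 2 mM, and slow addition of the hydrogen donor keeps reduction slower than cyclisation. One operation thus forges the hindered C2–C3 bond, closes the last ring and erases its own activating carboxyl group, leaving ring A free of functionality.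

Step 18
Reactants: 26 ring-A-closed carbonate
Product: 27 C6/C7 diol of the full skeleton
Conditions: K2CO3 (3 equiv), MeOH, 0 °C; 0.5 M HCl to pH 4
Reagents that add atoms: none
Why: Base-catalysed methanolysis (transesterification) of the cyclic carbonate should free the diol under conditions mild enough for the diosphenol, which is protected as its enolate, and for the hindered bridging ketone.

Step 19
Reactants: 27 C6/C7 diol
Product: 28 target CNP0124601.1
Conditions: TEMPO (10 mol %), PhI(OAc)2 (1.2 equiv), CH2Cl2, 0 °C → rt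
Reagents that add atoms: none
Why: Oxoammonium-mediated (TEMPO/PhI(OAc)2) oxidation is selective for the primary alcohol over the tertiary C6 hydroxyl and the alkenes and should stop at the aldehyde in the absence of water, completing the α-hydroxy aldehyde without diol cleavage.

**Compound list**

1 | 3-isopropylcatechol [3-(propan-2-yl)benzene-1,2-diol] | CC(C)c1cccc(O)c1O | starting material
2 | 2-(propan-2-yl)-6-{[2-(trimethylsilyl)ethoxy]methoxy}phenol | CC(C)c1cccc(OCOCC[Si](C)(C)C)c1O | intermediate
3 | 1-(SEM-oxy)-2-methoxy-3-(propan-2-yl)benzene | CC(C)c1cccc(OCOCC[Si](C)(C)C)c1OC | intermediate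
4 | (E)-4-methoxypent-3-en-2-one | CO/C(C)=C/C(C)=O | starting material
5 | [3-methoxy-4-(propan-2-yl)-2-(SEM-oxy)phenyl]lithium (ArLi; not isolated) | [Li]c1c(OCOCC[Si](C)(C)C)c(OC)c(C(C)C)cc1 | intermediate
6 | lithium (E)-2-Ar-4-methoxypent-3-en-2-olate (racemic; not isolated) | CO/C(C)=C/C(C)(O[Li])c1c(OCOCC[Si](C)(C)C)c(OC)c(C(C)C)cc1 | intermediate
7 | (E)-4-Ar-pent-3-en-2-one | CC(=O)/C=C(\C)c1c(OCOCC[Si](C)(C)C)c(OC)c(C(C)C)cc1 | intermediate
8 | (2R,3E)-4-Ar-pent-3-en-2-ol | C[C@@H](O)/C=C(\C)c1c(OCOCC[Si](C)(C)C)c(OC)c(C(C)C)cc1 | intermediate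
9 | 3,3-dimethylglutaric anhydride (4,4-dimethyloxane-2,6-dione) | CC1(C)CC(=O)OC(=O)C1 | starting material
10 | 2-(trimethylsilyl)ethanol | C[Si](C)(C)CCO | starting material
11 | 3,3-dimethyl-5-oxo-5-[2-(trimethylsilyl)ethoxy]pentanoic acid | OC(=O)CC(C)(C)CC(=O)OCC[Si](C)(C)C | intermediate
12 | 1-[(2R,3E)-4-Ar-pent-3-en-2-yl] 5-[2-(trimethylsilyl)ethyl] 3,3-dimethylpentanedioate | C[C@@H](OC(=O)CC(C)(C)CC(=O)OCC[Si](C)(C)C)/C=C(\C)c1c(OCOCC[Si](C)(C)C)c(OC)c(C(C)C)cc1 | intermediate
13 | bis(trimethylsilyl ketene acetal) of 12, C5 substituent cis to the allylic oxygen (not isolated) | C[C@@H](O/C(O[Si](C)(C)C)=C\C(C)(C)/C=C(/O[Si](C)(C)C)OCC[Si](C)(C)C)/C=C(\C)c1c(OCOCC[Si](C)(C)C)c(OC)c(C(C)C)cc1 | intermediate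
14 | (2S,3S,4E)-3-Ar-3-methyl-2-{2-methyl-4-oxo-4-[2-(trimethylsilyl)ethoxy]butan-2-yl}hex-4-enoic acid | C/C=C/[C@](C)(c1c(OCOCC[Si](C)(C)C)c(OC)c(C(C)C)cc1)[C@@H](C(=O)O)C(C)(C)CC(=O)OCC[Si](C)(C)C | intermediate
15 | (2S,3S)-3-Ar-3-methyl-2-{2-methyl-4-oxo-4-[2-(trimethylsilyl)ethoxy]butan-2-yl}pent-4-enoic acid | C=C[C@](C)(c1c(OCOCC[Si](C)(C)C)c(OC)c(C(C)C)cc1)[C@@H](C(=O)O)C(C)(C)CC(=O)OCC[Si](C)(C)C | intermediate
16 | mixed anhydride of 15 with trifluoroacetic acid (not isolated) | C=C[C@](C)(c1c(OCOCC[Si](C)(C)C)c(OC)c(C(C)C)cc1)[C@@H](C(=O)OC(=O)C(F)(F)F)C(C)(C)CC(=O)OCC[Si](C)(C)C | intermediate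
17 | 2-(trimethylsilyl)ethyl 3-[(1S,2S)-1-ethenyl-6-methoxy-1-methyl-3-oxo-5-(propan-2-yl)-7-(SEM-oxy)-2,3-dihydro-1H-inden-2-yl]-3-methylbutanoate | C=C[C@]1(C)c2c(OCOCC[Si](C)(C)C)c(OC)c(C(C)C)cc2C(=O)[C@H]1C(C)(C)CC(=O)OCC[Si](C)(C)C | intermediate
18 | 3-methylidene analogue of 17 (C6=C7H2 in place of C6=O; C5 and C10 unchanged) | C=C[C@]1(C)c2c(OCOCC[Si](C)(C)C)c(OC)c(C(C)C)cc2C(=C)[C@H]1C(C)(C)CC(=O)OCC[Si](C)(C)C | intermediate
19 | 3-hydroxy-3-(hydroxymethyl) analogue of 17 (6α-OH, 6β-CH2OH, 5α-H, 10β-Me) | C=C[C@]1(C)c2c(OCOCC[Si](C)(C)C)c(OC)c(C(C)C)cc2[C@@](O)(CO)[C@H]1C(C)(C)CC(=O)OCC[Si](C)(C)C | intermediate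
20 | cyclic carbonate of 19 (spiro-1,3-dioxolan-2-one at C6, ring oxygen α) | C=C[C@]1(C)c2c(OCOCC[Si](C)(C)C)c(OC)c(C(C)C)cc2[C@]3(OC(=O)OC3)[C@H]1C(C)(C)CC(=O)OCC[Si](C)(C)C | intermediate
21 | C11 phenol, 3-(indan-2-yl)-3-methylbutanoic acid (20 without SEM and TMSE) | C=C[C@]1(C)c2c(O)c(OC)c(C(C)C)cc2[C@]3(OC(=O)OC3)[C@H]1C(C)(C)CC(=O)O | intermediate
22 | 12-methoxy-11,14-quinone acid (ring C as 2-methoxy-3-isopropyl-1,4-benzoquinone fused to ring B) | C=C[C@]1(C)C2=C(C(=O)C(C(C)C)=C(OC)C2=O)[C@]3(OC(=O)OC3)[C@H]1C(C)(C)CC(=O)O | intermediate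
23 | 1,3-dioxoisoindolin-2-yl ester (N-acyloxyphthalimide) of 22 | C=C[C@]1(C)C2=C(C(=O)C(C(C)C)=C(OC)C2=O)[C@]3(OC(=O)OC3)[C@H]1C(C)(C)CC(=O)ON4C(=O)c5ccccc5C4=O | intermediate
24 | 4-epi-trans-communic acid, (1R,4aR,5S,8aR)-1,4a-dimethyl-6-methylidene-5-[(2E)-3-methylpenta-2,4-dien-1-yl]decahydronaphthalene-1-carboxylic acid | C=C1CC[C@@H]2[C@](C)(CCC[C@@]2(C)C(=O)O)[C@H]1C/C=C(\C)C=C | starting material
25 | [5+2] adduct: 11-hydroxy-9(11)-ene-12,14-dione with C8 and C13 bridged by C15′H2–C14′H(labdane), labdane substituent endo; C10 vinyl and C4–CH2–CO2N(phthaloyl) arm open; C6/C7 carbonate | C=C1CC[C@@H]2[C@](C)(CCC[C@@]2(C)C(=O)O)[C@H]1C/C=C(\C)[C@@H]1C[C@@]23C(=O)[C@]1(C(C)C)C(=O)C(O)=C2[C@@](C)(C=C)[C@H](C(C)(C)CC(=O)ON5C(=O)c6ccccc6C5=O)[C@@]34OC(=O)OC4 | intermediate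
26 | ring-A-closed compound: target skeleton with C6/C7 cyclic carbonate in place of the hydroxy-aldehyde | C=C1CC[C@@H]2[C@](C)(CCC[C@@]2(C)C(=O)O)[C@H]1C/C=C(\C)[C@@H]1C[C@@]23C(=O)[C@]1(C(C)C)C(=O)C(O)=C2[C@@]1(C)CCCC(C)(C)[C@@H]1[C@@]34OC(=O)OC4 | intermediate
27 | 6α-hydroxy-6β-(hydroxymethyl) compound (target with CH2OH in place of CHO) | C=C1CC[C@@H]2[C@](C)(CCC[C@@]2(C)C(=O)O)[C@H]1C/C=C(\C)[C@@H]1C[C@@]23C(=O)[C@]1(C(C)C)C(=O)C(O)=C2[C@@]1(C)CCCC(C)(C)[C@@H]1[C@]3(O)CO | intermediate
28 | CNP0124601.1: 6α-hydroxy-6β-formyl ring-B-contracted abietane 11-hydroxy-9(11)-ene-12,14-dione, C8/C13 bridged by C15′–C14′ of labda-8′(17′),12′E-dien-18′-oic acid | C=C1CC[C@@H]2[C@](C)(CCC[C@@]2(C)C(=O)O)[C@H]1C/C=C(\C)[C@@H]1C[C@@]23C(=O)[C@]1(C(C)C)C(=O)C(O)=C2[C@@]1(C)CCCC(C)(C)[C@@H]1[C@]3(O)C=O | target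

Total step count: 19
Longest linear sequence: 18 steps (1 → 28 through steps 1–4 and 6–19; step 5 is a side branch)

**Steps most likely to fail**

Step 16. The titanium-bound zwitterion may collapse through oxygen (formal [3+2]) or revert before the methyl group is lost. The diene may also react with poor facial selectivity or through its trisubstituted alkene. The fallback sets out from 23: the vinylogous methyl ester is cleaved with BCl3 (CH2Cl2, −78 °C) to give the hydroxyquinone redox-active ester F1. F1 then undergoes the perezone-type [5+2] cycloaddition with 24 under BF3·OEt2 (CH2Cl2, −78 → −20 °C), in which a proton instead of a methyl cation is lost. The route is rejoined at 25.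

Step 17. Hydrogen-atom transfer to the open-chain C3 radical may outrun the slow 6-endo addition to the unactivated vinyl group, giving plain reductive decarboxylation. The fallback sets out from 25 and separates ring closure from reduction. Decarboxylative iodination (LiI, PPh3 20 mol %, blue LEDs, acetone) should give the neopentyl iodide F2. Iodine-atom-transfer cyclisation (Bu3SnSnBu3 10 mol %, sun lamp, benzene, 80 °C) has no hydrogen donor present and the chain is carried by iodine transfer; it should give the secondary iodide F3 as C1 epimers, which is of no consequence. Bu3SnH with AIBN (toluene, 80 °C) then removes the iodine and the route is rejoined at 26.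

Step 8. The catalyst may fail to engage the E-propenyl group next to the quaternary C10, giving no turnover or double-bond migration. The fallback sets out from 14: Lemieux–Johnson cleavage (OsO4 2 mol %, NaIO4, 2,6-lutidine, dioxane/H2O) should give the non-enolisable aldehyde F4. Wittig methylenation (Ph3P=CH2 from Ph3PCH3Br and KOtBu, THF, 0 °C) then rejoins the route at 15.

**Further compounds**

F1 | step 16 | hydroxyquinone redox-active ester (23 with C12–OH in place of C12–OMe) | C=C[C@]1(C)C2=C(C(=O)C(C(C)C)=C(O)C2=O)[C@]3(OC(=O)OC3)[C@H]1C(C)(C)CC(=O)ON4C(=O)c5ccccc5C4=O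
F2 | step 17 | neopentyl iodide (25 with C4–CH2I in place of the C4–CH2–CO2N(phthaloyl) arm) | C=C1CC[C@@H]2[C@](C)(CCC[C@@]2(C)C(=O)O)[C@H]1C/C=C(\C)[C@@H]1C[C@@]23C(=O)[C@]1(C(C)C)C(=O)C(O)=C2[C@@](C)(C=C)[C@H](C(C)(C)CI)[C@@]34OC(=O)OC4
F3 | step 17 | secondary iodide (26 bearing iodine at C1, C1 epimers) | C=C1CC[C@@H]2[C@](C)(CCC[C@@]2(C)C(=O)O)[C@H]1C/C=C(\C)[C@@H]1C[C@@]23C(=O)[C@]1(C(C)C)C(=O)C(O)=C2[C@@]1(C)C(I)CCC(C)(C)[C@@H]1[C@@]34OC(=O)OC4
F4 | step 8 | aldehyde (14 with C10–CHO in place of the propenyl group) | O=C[C@](C)(c1c(OCOCC[Si](C)(C)C)c(OC)c(C(C)C)cc1)[C@@H](C(=O)O)C(C)(C)CC(=O)OCC[Si](C)(C)C
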